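**Retrosynthetic overview**

- Target 23 is the chain A–CH2–B–CH2–C–CH2–D–CH2–E. The two outer bridges are cut last: the free carbon of rings B and D of trimer nonaol 18 is aminomethylated and then alkylates C6 of the end-ring triketone 21 through an ortho-quinone methide. 18 comes from octamethyl ether 17 by ether cleavage.
- The strategy rests on ring C: its butanoyl-bearing carbon lies between two oxygen-bearing ring carbons. The adjacent C(butanoyl)/C(OH) pair of 17 is therefore cut back to an aryne flanked by a methoxy carbon, generated from silyl triflate 14, plus butanoic acid 15 (one C–O and one C–C bond made together).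
- 14 comes from bromophenol trimer 10 by bromine–lithium exchange, retro-Brook silyl shift and triflation, with the ring B and D ketones masked as silyl enol ethers. 10 comes from the ring C bis(hydroxymethyl)bromophenol 9 and two molecules of ketone 3; ring C carries the electrophilic carbons, so no partner can self-condense.
- No ring is built. Rings B and D are 1,3,5-trimethoxybenzene, ring C is 3,5-dimethoxyphenol, rings A and E are phloroglucinol. Order of joining: C with B and D, then the ring C acyl/hydroxyl pair, then A and E.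

Key step: step 9

Remark: the end rings are drawn in the enol tautomer of the target SMILES; the target has no stereocentre. The silyl enol ethers of 11–13 are drawn Z, and either geometry returns the ketone.

**Route**

Step 1
Reactants: 1 1,3,5-trimethoxybenzene; 2 butanoyl chloride
Product: 3 1-(2,4,6-trimethoxyphenyl)butan-1-one
Conditions: Bi(OTf)3 (5 mol %), MeNO2, rt
Reagents that add atoms: none
Why: Friedel–Crafts acylation; the arene is activated enough for a catalytic Lewis acid, and the acyl group deactivates the ring against a second acylation.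

Step 2
Reactants: 4 3,5-dimethoxyphenol
Product: 5 3,5-dimethoxyphenyl N,N-diethylcarbamate
Conditions: Et2NCOCl, K2CO3, MeCN, reflux
Reagents that add atoms: diethylcarbamoyl chloride, CCN(CC)C(Cl)=O
Why: O-carbamoylation of the phenoxide installs the directing group for ortho-metalation.

Step 3
Reactants: 5 3,5-dimethoxyphenyl N,N-diethylcarbamate
Product: 7 2-bromo-3,5-dimethoxyphenyl N,N-diethylcarbamate, via aryllithium 6 (not isolated)
Conditions: s-BuLi, TMEDA, THF, −78 °C; then BrCCl2CCl2Br, −78 °C → rt
Reagents that add atoms: 1,2-dibromo-1,1,2,2-tetrachloroethane, BrC(Cl)(Cl)C(Cl)(Cl)Br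
Why: Directed ortho-metalation; the carbamate and the flanking methoxy group together place lithium on the carbon between them, and the polyhaloethane transfers bromine to the aryllithium before any anionic Fries shift at −78 °C.

Step 4
Reactants: 7 2-bromo-3,5-dimethoxyphenyl N,N-diethylcarbamate
Product: 8 2-bromo-3,5-dimethoxyphenol
Conditions: NaOH, EtOH/H2O, reflux; then aq. HCl
Reagents that add atoms: none
Why: Base hydrolysis of the aryl carbamate should free the phenol, the aryl bromide being inert to hydroxide.

Step 5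
Reactants: 8 2-bromo-3,5-dimethoxyphenol
Product: 9 2-bromo-4,6-bis(hydroxymethyl)-3,5-dimethoxyphenol
Conditions: 37 % aq. CH2O (excess), NaOH (1.1 equiv), H2O/MeOH, 0 °C → rt; AcOH to pH 6; used directly
Reagents that add atoms: formaldehyde, C=O
Why: Lederer–Manasse hydroxymethylation; the phenoxide adds to formaldehyde at its only open ortho and para carbons, and excess formaldehyde at low temperature keeps diarylmethane formation down.

Step 6
Reactants: 9 2-bromo-4,6-bis(hydroxymethyl)-3,5-dimethoxyphenol; 3 1-(2,4,6-trimethoxyphenyl)butan-1-one (two molecules react; 6 equiv used, excess recovered)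
Product: 10 2-bromo-4,6-bis[(3-butanoyl-2,4,6-trimethoxyphenyl)methyl]-3,5-dimethoxyphenol
Conditions: TsOH·H2O (10 mol %), 1,1,1,3,3,3-hexafluoropropan-2-ol (HFIP)/CH2Cl2, 0 °C → rt
Reagents that add atoms: none
Why: Friedel–Crafts benzylation; the ortho- and para-hydroxybenzyl cations from 9 are captured at the carbon between two methoxy groups of 3, ring C has no free carbon for self-condensation, and the excess of 3 suppresses double alkylation of one ketone ring.

Step 7
Reactants: 10 2-bromo-4,6-bis[(3-butanoyl-2,4,6-trimethoxyphenyl)methyl]-3,5-dimethoxyphenol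
Product: 11 [2-bromo-3,5-dimethoxy-4,6-bis({2,4,6-trimethoxy-3-[(Z)-1-(trimethylsilyloxy)but-1-enyl]phenyl}methyl)phenoxy]trimethylsilane
Conditions: TMSOTf (3.6 equiv), Et3N, CH2Cl2, 0 °C → rt; salts removed with pentane, crude used
Reagents that add atoms: trimethylsilyl trifluoromethanesulfonate, C[Si](C)(C)OS(=O)(=O)C(F)(F)F
Why: Silylation by soft enolization covers the phenol as the silyl ether needed for the silyl shift and turns both aryl ketones into silyl enol ethers, which removes the electrophilic carbonyls before n-BuLi is used.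

Step 8
Reactants: 11 tris(trimethylsilyl) derivative of 10
Product: 14 4,6-bis[(3-butanoyl-2,4,6-trimethoxyphenyl)methyl]-3,5-dimethoxy-2-(trimethylsilyl)phenyl trifluoromethanesulfonate, via lithium 2-silylphenoxide 12 (not isolated), via bis-enol-ether aryl triflate 13 (not isolated)
Conditions: n-BuLi, THF, −100 → −78 °C; PhNTf2, −78 °C → rt; then 1 M aq. HCl, THF, 0 °C
Reagents that add atoms: N-phenylbis(trifluoromethanesulfonimide), O=S(=O)(N(c1ccccc1)S(=O)(=O)C(F)(F)F)C(F)(F)F
Why: Bromine–lithium exchange at −100 °C should outrun attack on the silyl enol ethers, the ortho-lithio aryl silyl ether undergoes the retro-Brook 1,3 O→C silyl shift to phenoxide 12, PhNTf2 triflates the phenoxide without touching the enol ethers, and dilute acid returns both ketones while the arylsilane on the triflate-deactivated ring is kept.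

Step 9
Reactants: 14 ring C silyl triflate; 15 butanoic acid
Product: 17 1-{3,5-bis[(3-butanoyl-2,4,6-trimethoxyphenyl)methyl]-2-hydroxy-4,6-dimethoxyphenyl}butan-1-one, via ring C aryne 16 (not isolated)
Conditions: CsF (4 equiv), 15 (1.5 equiv), THF, 125 °C, sealed tube
Reagents that add atoms: none
Why: Fluoride attacks silicon and triflate leaves to give aryne 16; caesium butanoate adds through oxygen to the aryne carbon remote from the methoxy-bearing carbon (the former triflate carbon), and the aryl anion formed beside the methoxy group attacks the ester carbonyl through a four-membered transition state, so the acyl group passes from oxygen to carbon and the ortho-hydroxyaryl ketone results after protonation. The closest known reaction type is the formal insertion of arynes into the O–C(acyl) bond of carboxylic acids with CsF in hot THF. No ring is closed and no stereocentre is formed. The step needs regioselective addition to an unsymmetrical aryne: the inductively withdrawing methoxy group distorts the triple bond so that the nucleophile enters at the far carbon and the charge develops next to oxygen, which should outweigh the weak steric bias of the arylmethyl group on the other flank. It also needs the acyl shift to outrun protonation of the aryl anion, which the hot, weakly solvating medium and the small amount of free acid favour; the ring is otherwise fully substituted, and the ketones and the lone C–H of rings B and D are poor aryne traps next to the carboxylate.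

Step 10
Reactants: 17 octamethyl ether trimer
Product: 18 1-{3,5-bis[(3-butanoyl-2,4,6-trihydroxyphenyl)methyl]-2,4,6-trihydroxyphenyl}butan-1-one
Conditions: BBr3 (excess), CH2Cl2, −78 °C → rt; then MeOH, H2O
Reagents that add atoms: none
Why: Lewis-acid ether cleavage; BBr3 binds each methoxy oxygen and bromide removes the methyl group by SN2, chelation to the carbonyls speeding the ortho ethers and the excess taking the three para ethers.

Step 11
Reactants: 19 phloroglucinol; 2 butanoyl chloride
Product: 20 1-(2,4,6-trihydroxyphenyl)butan-1-one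
Conditions: AlCl3, MeNO2/CH2Cl2, 0 → 40 °C; aq. HCl
Reagents that add atoms: none
Why: Friedel–Crafts acylation of phloroglucinol stops at monoacylation because the chelated acyl group deactivates the ring.

Step 12
Reactants: 20 1-(2,4,6-trihydroxyphenyl)butan-1-one
Product: 21 2-butanoyl-3,5-dihydroxy-4,4-dimethylcyclohexa-2,5-dien-1-one (butyrylfilicinic acid)
Conditions: NaOMe, MeI, MeOH, 0 °C → rt
Reagents that add atoms: iodomethane, CI
Why: Dearomatizing C-methylation of the acylphloroglucinol polyanion; the second methyl group enters the carbon that already carries the first, giving the gem-dimethyl triketone.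

Step 13
Reactants: 18 trimer nonaol
Product: 22 1-{3,5-bis({3-butanoyl-5-[(dimethylamino)methyl]-2,4,6-trihydroxyphenyl}methyl)-2,4,6-trihydroxyphenyl}butan-1-one
Conditions: Me2N=CH2+ I− (2.1 equiv), Et3N, MeCN, 0 °C → rt
Reagents that add atoms: N,N-dimethylmethyleneiminium iodide, C[N+](C)=C.[I-]
Why: Mannich reaction; the preformed iminium ion can attack only the single unsubstituted carbon of ring B and of ring D, and no free formaldehyde is present to bridge two trimers.

Step 14
Reactants: 22 bis-Mannich base; 21 butyrylfilicinic acid (two molecules react; 4 equiv used)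
Product: 23 target CNP0188003.0
Conditions: 1,4-dioxane, 90 °C
Reagents that add atoms: none
Why: Thermal loss of dimethylamine from each ortho-hydroxybenzylamine gives an ortho-quinone methide that is captured in a Michael addition by C6 of triketone 21, and rearomatization leaves the methylene bridge; no stereocentre is formed.

**Compound list**

1 | 1,3,5-trimethoxybenzene | COc1cc(OC)cc(OC)c1 | starting material
2 | butanoyl chloride | CCCC(=O)Cl | starting material
3 | 1-(2,4,6-trimethoxyphenyl)butan-1-one | CCCC(=O)c1c(OC)cc(OC)cc1OC | intermediate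
4 | 3,5-dimethoxyphenol | COc1cc(O)cc(OC)c1 | starting material
5 | 3,5-dimethoxyphenyl N,N-diethylcarbamate | CCN(CC)C(=O)Oc1cc(OC)cc(OC)c1 | intermediate
6 | 2-lithio-3,5-dimethoxyphenyl N,N-diethylcarbamate | [Li]c1c(OC)cc(OC)cc1OC(=O)N(CC)CC | intermediate (not isolated)
7 | 2-bromo-3,5-dimethoxyphenyl N,N-diethylcarbamate | CCN(CC)C(=O)Oc1cc(OC)cc(OC)c1Br | intermediate
8 | 2-bromo-3,5-dimethoxyphenol | COc1cc(O)c(Br)c(OC)c1 | intermediate
9 | 2-bromo-4,6-bis(hydroxymethyl)-3,5-dimethoxyphenol | COc1c(CO)c(O)c(Br)c(OC)c1CO | intermediate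
10 | 2-bromo-4,6-bis[(3-butanoyl-2,4,6-trimethoxyphenyl)methyl]-3,5-dimethoxyphenol | CCCC(=O)c1c(OC)cc(OC)c(Cc2c(O)c(Br)c(OC)c(Cc3c(OC)cc(OC)c(C(=O)CCC)c3OC)c2OC)c1OC | intermediate
11 | [2-bromo-3,5-dimethoxy-4,6-bis({2,4,6-trimethoxy-3-[(Z)-1-(trimethylsilyloxy)but-1-enyl]phenyl}methyl)phenoxy]trimethylsilane | CC/C=C(\O[Si](C)(C)C)c1c(OC)cc(OC)c(Cc2c(O[Si](C)(C)C)c(Br)c(OC)c(Cc3c(OC)cc(OC)c(/C(O[Si](C)(C)C)=C/CC)c3OC)c2OC)c1OC | intermediate
12 | lithium 3,5-dimethoxy-4,6-bis({2,4,6-trimethoxy-3-[(Z)-1-(trimethylsilyloxy)but-1-enyl]phenyl}methyl)-2-(trimethylsilyl)phenoxide | [Li+].CC/C=C(\O[Si](C)(C)C)c1c(OC)cc(OC)c(Cc2c([O-])c([Si](C)(C)C)c(OC)c(Cc3c(OC)cc(OC)c(/C(O[Si](C)(C)C)=C/CC)c3OC)c2OC)c1OC | intermediate (not isolated)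
13 | 3,5-dimethoxy-4,6-bis({2,4,6-trimethoxy-3-[(Z)-1-(trimethylsilyloxy)but-1-enyl]phenyl}methyl)-2-(trimethylsilyl)phenyl trifluoromethanesulfonate | CC/C=C(\O[Si](C)(C)C)c1c(OC)cc(OC)c(Cc2c(OS(=O)(=O)C(F)(F)F)c([Si](C)(C)C)c(OC)c(Cc3c(OC)cc(OC)c(/C(O[Si](C)(C)C)=C/CC)c3OC)c2OC)c1OC | intermediate (not isolated)
14 | 4,6-bis[(3-butanoyl-2,4,6-trimethoxyphenyl)methyl]-3,5-dimethoxy-2-(trimethylsilyl)phenyl trifluoromethanesulfonate | C[Si](C)(C)c1c(OS(=O)(=O)C(F)(F)F)c(Cc2c(OC)cc(OC)c(C(=O)CCC)c2OC)c(OC)c(Cc2c(OC)cc(OC)c(C(=O)CCC)c2OC)c1OC | intermediate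
15 | butanoic acid | CCCC(=O)O | starting material
16 | ring C aryne, 3,5-bis[(3-butanoyl-2,4,6-trimethoxyphenyl)methyl]-4,6-dimethoxybenzyne | COC1=C(Cc2c(OC)cc(OC)c(C(=O)CCC)c2OC)C(OC)=C(Cc2c(OC)cc(OC)c(C(=O)CCC)c2OC)C#C1 | intermediate (not isolated)
17 | 1-{3,5-bis[(3-butanoyl-2,4,6-trimethoxyphenyl)methyl]-2-hydroxy-4,6-dimethoxyphenyl}butan-1-one | CCCC(=O)c1c(O)c(Cc2c(OC)cc(OC)c(C(=O)CCC)c2OC)c(OC)c(Cc2c(OC)cc(OC)c(C(=O)CCC)c2OC)c1OC | intermediate
18 | 1-{3,5-bis[(3-butanoyl-2,4,6-trihydroxyphenyl)methyl]-2,4,6-trihydroxyphenyl}butan-1-one | CCCC(=O)c1c(O)c(Cc2c(O)cc(O)c(C(=O)CCC)c2O)c(O)c(Cc2c(O)cc(O)c(C(=O)CCC)c2O)c1O | intermediate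
19 | phloroglucinol (benzene-1,3,5-triol) | Oc1cc(O)cc(O)c1 | starting material
20 | 1-(2,4,6-trihydroxyphenyl)butan-1-one | CCCC(=O)c1c(O)cc(O)cc1O | intermediate
21 | 2-butanoyl-3,5-dihydroxy-4,4-dimethylcyclohexa-2,5-dien-1-one | CCCC(=O)C1=C(O)C(C)(C)C(O)=CC1=O | intermediate
22 | 1-{3,5-bis({3-butanoyl-5-[(dimethylamino)methyl]-2,4,6-trihydroxyphenyl}methyl)-2,4,6-trihydroxyphenyl}butan-1-one | CCCC(=O)c1c(O)c(Cc2c(O)c(CN(C)C)c(O)c(C(=O)CCC)c2O)c(O)c(Cc2c(O)c(CN(C)C)c(O)c(C(=O)CCC)c2O)c1O | intermediate
23 | CNP0188003.0, pentameric methylene-bridged butyrylphloroglucinol with two butyrylfilicinic acid end rings | CCCC(=O)C1=C(O)C(C)(C)C(O)=C(Cc2c(O)c(Cc3c(O)c(Cc4c(O)c(CC5=C(O)C(C)(C)C(O)=C(C(=O)CCC)C5=O)c(O)c(C(=O)CCC)c4O)c(O)c(C(=O)CCC)c3O)c(O)c(C(=O)CCC)c2O)C1=O | target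

**Step count and risks**

Total step count: 14. Longest linear sequence: 11 steps (steps 2–10, 13 and 14, from 3,5-dimethoxyphenol 4).

Steps most likely to fail:

1. Step 9. The aryl anion may be protonated before the acyl group shifts, leaving only O-arylation. The aryne may also be captured within the molecule by a neighbouring methoxy oxygen, or the carboxylate may enter at the wrong aryne carbon. Fallback (sets out from 4, returns at 17): 3,5-dimethoxyphenol 4 would be C-acylated ortho to the hydroxyl with butanoyl chloride 2 (BF3·OEt2, O-acylation and Fries shift) to 1-(2-hydroxy-4,6-dimethoxyphenyl)butan-1-one F1. Hydroxymethylation of its two free ring carbons (aq. CH2O, NaOH) would give 1-[2-hydroxy-3,5-bis(hydroxymethyl)-4,6-dimethoxyphenyl]butan-1-one F2. Friedel–Crafts benzylation of ketone 3 with F2 (TsOH·H2O, HFIP) would then give 17 with the ring C acyl group in place from the start, so that no aryne is needed.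

2. Step 10. Cleavage of the three ethers para to the acyl groups may stall, and the HBr formed may protonate the electron-rich rings at the bridge carbons and cause scission or exchange of the diarylmethane links. Fallback (sets out from 17, returns at 18): BCl3 (CH2Cl2, −78 → 0 °C) would remove only the five methyl ethers ortho to a butanoyl group by chelation, giving 1-{3,5-bis[(3-butanoyl-2,4-dihydroxy-6-methoxyphenyl)methyl]-2,6-dihydroxy-4-methoxyphenyl}butan-1-one F3. The three remaining ethers, each para to an acyl group, would then be cleaved by SN2 attack of EtSNa in DMF at 110 °C, without acid, to give 18.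

3. Step 14. At 90 °C the methylene bridges may exchange by retro-Michael loss and re-addition, and the end ring may be alkylated twice. Fallback (sets out from 21, returns at 23): 21 would be aminomethylated at C6 (Me2N=CH2+ I−, Et3N, MeCN) to 2-butanoyl-6-[(dimethylamino)methyl]-3,5-dihydroxy-4,4-dimethylcyclohexa-2,5-dien-1-one F4. F4 (2.2 equiv) would be warmed with nonaol 18 in 1,4-dioxane at 60 °C, so that the 6-methylene triketone formed by loss of dimethylamine is captured by the free carbon of rings B and D, which reverses the roles of electrophile and nucleophile and gives 23.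

**Further compounds**

F1 | step 9 | 1-(2-hydroxy-4,6-dimethoxyphenyl)butan-1-one | CCCC(=O)c1c(O)cc(OC)cc1OC
F2 | step 9 | 1-[2-hydroxy-3,5-bis(hydroxymethyl)-4,6-dimethoxyphenyl]butan-1-one | CCCC(=O)c1c(O)c(CO)c(OC)c(CO)c1OC
F3 | step 10 | 1-{3,5-bis[(3-butanoyl-2,4-dihydroxy-6-methoxyphenyl)methyl]-2,6-dihydroxy-4-methoxyphenyl}butan-1-one | CCCC(=O)c1c(O)c(Cc2c(OC)cc(O)c(C(=O)CCC)c2O)c(OC)c(Cc2c(OC)cc(O)c(C(=O)CCC)c2O)c1O
F4 | step 14 | 2-butanoyl-6-[(dimethylamino)methyl]-3,5-dihydroxy-4,4-dimethylcyclohexa-2,5-dien-1-one | CCCC(=O)C1=C(O)C(C)(C)C(O)=C(CN(C)C)C1=O
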